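## Structural features

The target is a 2-oxabicyclo[2.2.2]octane-3,5-dione cage (a δ-lactone, O2–C3, bridged by the C5 ketone) spiro-joined through C8 to a tetrahydropyran carrying methyls at C3', C5', C6' and an acetate at C4'. Nine stereocentres run unbroken from C6' through C5', C4', C3', C8, C7 and C1 to C6, and the quaternary C4 closes the cage. C8 (ether carbon, spiro) and C4 (methyl, lactone carbonyl, ketone) are neighbours and both fully substituted. In the pyran chair the three methyls are equatorial and the acetate axial; C7 is axial on C8, hence 1,3-diaxial to the C4' oxygen, and C4 is equatorial. The lactone oxygen on C1 is β to the C5 ketone, so an enolate at C6 can expel the carboxylate, and the keto lactone with quaternary C4 is open to retro-Claisen attack. The C6 methyl points into the crowded gap toward the C7–C8 bridge, which is likely the less stable epimer, so C6 has to be set kinetically and late. The real difficulty is the C8–C4 bond between two fully substituted carbons together with the configuration of C8. The key step uses two features: C8–C4 can pre-exist as the double bond of an exocyclic β-alkoxyacrylate on the finished pyran, and the chain C7–C1–C6–C5 with its two methyls is the skeleton of methyl 2-methyl-3-oxopentanoate, so the carbocycle closes by C7→C8 and C4→C5.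

## Logic of the disconnections

**24 ⇒ 23.** The C6–H bond is cut and replaced by C6–Cl. C6 is the only epimerisable centre, its methyl sits on the hindered side, and an enolate cannot be used next to the lactone oxygen. The gain is that all basic steps run on a compound without C6–H. The forward step must deliver a hydrogen atom to a planar C6 from the open face.

**23 ⇒ 22 ⇒ 21.** The C4' O–acyl bond and then the C4' O–H are traded for an ether, so the acetate never meets carbanion chemistry. The forward steps need an acetal cleavage that spares lactone, ketone and the ring ether, and an acylation of a hindered axial alcohol.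

**21 ⇒ 19 (through 20).** The lactone bond C3–O2 and the C1–H bond are cut. This opens the cage to a spiro cyclohexanedione. The forward step needs hydride at C1 and not C5, from the face that leaves the hydroxyl cis to the ester, since only that alcohol can bridge.

**19 ⇒ 18.** The C6–Cl bond is cut. 18 is an enolised 1,3-dione whose carbonyls a hydride cannot tell apart; the chloride turns them into two ketones of different hindrance. The forward step only needs monochlorination at C6.

**18 ⇒ 14 + 15.** C7–C8 and C4–C5 are cut. This removes the carbocycle and three stereocentres at once, leaves every remaining stereocentre in a monocyclic pyran, and uses a commercial keto ester. The forward step needs conjugate addition to a tetrasubstituted acceptor and control of C8, C4 and C7.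

**14 ⇒ 12 (through 13).** The O1'–C8 bond and the alkene are cut by a hydration/ring-opening, giving an acyclic keto ester. The forward step must place the double bond exocyclic and conjugated without disturbing C3'.

**12 ⇒ 8 + 9 (through 11).** The bond between C8 and the future C4 is cut as an aldol followed by oxidation. This separates the propanoate unit; no stereocontrol is required.

**8 ⇒ 5 (through 7 and 6).** The C3'–C4' bond is cut as a crotylboration, with C8 later revealed by alkene cleavage. Two stereocentres come from one step. The forward step must give the 3,4-anti, 4,5-anti triad.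

**5 ⇒ 1 (through 4 and 3).** The C5'–CH3 bond is cut. The chiral pool supplies C6', and the forward alkylation must be anti.

## Other disconnections considered

**Alternative 1:** The cut is through C8–C3' and O1'–C6', with the acetate arising from a temporary O1'–C4' bond. Cage ketone A2 would be irradiated with diene A3; carbonyl–alkene [2+2] cycloaddition at the internal Z alkene would give spiro-oxetane A1. Acetate would then open the oxetane at C4' with inversion, and the freed O1'–H would add across the vinyl group to close the pyran.
- In favour: the cage comes from a symmetric precursor, C8–C3' is made without anionic chemistry, the acetate enters with no protecting group on C4', and the sequence is clearly shorter. On step and protecting-group economy it is the better plan.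
- Against: both alkene carbons of A3 are secondary, so the 1,4-biradical has little regiochemical bias. A triplet biradical can scramble the Z geometry. The ketone of A2 is flanked by quaternary C4 and is β to the lactone carbonyl, so α-cleavage competes. Both partners are chiral, so ketone face and alkene face must match. Lewis-acid opening of the oxetane is more likely to break the tertiary C8–O bond than the secondary C4'–O bond. A1 carries C6 opposite to 24 and C5 as a silyl ether, so an oxidation and a kinetic correction at C6 still follow.
- Comparison: the two plans are equal in that neither key step has precedent on this substrate class and both need a late operation at C6. The alternative is better on length; the chosen plan leaves fewer selectivities to chance.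

**Alternative 2:** Only C4–C5 is cut. Spiro lactone A5, carrying the C6–C5 chain on C1 as an N-methoxy-N-methyl amide, would be deprotonated at C4; the lactone enolate would acylate itself on the amide carbon to give A4 after work-up. Desilylation and acetylation would finish.
- In favour: Claisen-type acylation by this amide class is established. The tetrahedral chelate holds until quench, shielding the new ketone from retro-Claisen attack and from enolisation at C6. C4 can only be joined on the ring face carrying the side chain, so its configuration is fixed by the tether. On C4 control and on precedent this plan is the better one.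
- Against: the bridge needs a boat with C4 and the C1 side chain both in flagpole positions. The C4 enolate has O1' in the β position and can open the pyran, with no irreversible step to pull it back. Deprotonation at C6 would expel O2 from C1 and destroy the lactone. A5 already contains C8 with C7 and C4 attached, so the hardest bonds are only moved upstream, at the cost of a much longer linear sequence.
- Comparison: equal exposure to loss of O1' from the C4 enolate; better certainty at C4 and C6; worse step economy and no answer to how C8 is built.

**Alternative 3:** The cut is again through C8–C3' and O1'–C6', now from meso cage diketone A7. A chiral Lewis acid would bind the lactone carbonyl and one of the two enantiotopic ketones; Mukaiyama aldol addition of siloxydiene A8 and oxa-Michael closure of the tertiary alkoxide would give spiro pyranone A6.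
- In favour: it is by far the shortest plan, takes absolute configuration from a catalyst, and uses the hidden mirror symmetry of the cage. The all-equatorial methyl pattern is the thermodynamic outcome of a reversible oxa-Michael step. The later reduction of the C4' ketone should be steered to the axial alcohol by the axial C7. On step economy and on C4' it is the better plan.
- Against: one step must select the ketone, the ketone face and the diene face at a carbonyl flanked by a quaternary carbon. The tertiary aldolate can revert. A7 is a doubly activated β-keto lactone open to retro-Claisen cleavage. The second ketone must survive the reduction. A6 still has C6 as in A7, so an inversion to the more hindered epimer on a base-sensitive β-acyloxy ketone remains.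
- Comparison: equal in that the key step lacks direct precedent and C6 must be set at the end. The alternative is better on length and convergence; the chosen plan takes every stereocentre outside the key step from well-known control elements and sets C6 in a purpose-built last step.

Key step: step 10

Remark: the structures are internally consistent, and two points are changed. C6 of the annulation product lies between two carbonyls and is enolised, so it is drawn without a configuration. The C4' ether is methoxymethyl instead of a bulky silyl group, because C7 has to sit 1,3-diaxial to that oxygen and the small acetal can bind lithium. The alkene of 14 is taken as Z; the E isomer would converge in step 10, since C4 is set only after the double bond has become an enolate.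

## Route

Step 1
Reactants: 1 methyl (R)-3-hydroxybutanoate
Product: 3 methyl (2R,3R)-3-hydroxy-2-methylbutanoate, via dilithium alkoxide enolate 2 (not isolated)
Conditions: LiN(iPr)2 (2.2 equiv), THF, −78 to −20 °C; MeI, DMPU, −78 to 0 °C
Reagents that add atoms: iodomethane CI
Why: Fráter–Seebach alkylation: the chelated dilithium alkoxide enolate 2 is methylated on the face away from the C3 methyl, which sets the new centre anti to the hydroxyl (2R,3R).

Step 2
Reactants: 3 methyl (2R,3R)-3-hydroxy-2-methylbutanoate
Product: 4 methyl (2R,3R)-3-[(tert-butyldimethylsilyl)oxy]-2-methylbutanoate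
Conditions: TBSCl, imidazole, DMF, 25 °C
Reagents that add atoms: tert-butyldimethylsilyl chloride CC(C)(C)[Si](C)(C)Cl
Why: Standard silylation of a secondary alcohol; the silyl ether masks the future ring oxygen O1' through the chain-building steps.

Step 3
Reactants: 4 methyl (2R,3R)-3-[(tert-butyldimethylsilyl)oxy]-2-methylbutanoate
Product: 5 (2R,3R)-3-[(tert-butyldimethylsilyl)oxy]-2-methylbutanal
Conditions: iBu2AlH (1.05 equiv), CH2Cl2, −78 °C; MeOH, aq. KNaC4H4O6
Reagents that add atoms: none
Why: Partial reduction of a methyl ester: the aluminium hemiacetal is stable at −78 °C and releases the aldehyde only on work-up, so the α-centre is not exposed to base.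

Step 4
Reactants: 5 (2R,3R)-3-[(tert-butyldimethylsilyl)oxy]-2-methylbutanal
Product: 6 (3S,4S,5S,6R)-6-[(tert-butyldimethylsilyl)oxy]-3,5-dimethylhept-1-en-4-ol
Conditions: (R,R)-diisopropyl tartrate (E)-crotylboronate (1.5 equiv), 4 Å molecular sieves, PhMe, −78 °C; aqueous work-up
Reagents that add atoms: diisopropyl (4R,5R)-2-[(2E)-but-2-en-1-yl]-1,3,2-dioxaborolane-4,5-dicarboxylate C/C=C/CB1O[C@@H](C(=O)OC(C)C)[C@H](C(=O)OC(C)C)O1
Why: Tartrate-controlled (E)-crotylboration through a closed chair transition state: the E geometry gives the 3,4-anti pair and the (R,R)-tartrate directs attack to the Si face of the aldehyde, which sets C4' and C3' 4,5-anti to the existing methyl. For an α-methyl β-silyloxy aldehyde this is expected to be the matched pairing.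

Step 5
Reactants: 6 (3S,4S,5S,6R)-6-[(tert-butyldimethylsilyl)oxy]-3,5-dimethylhept-1-en-4-ol
Product: 7 tert-butyl{[(2R,3S,4S,5S)-4-(methoxymethoxy)-3,5-dimethylhept-6-en-2-yl]oxy}dimethylsilane
Conditions: MOMCl, iPr2NEt, Bu4NI (cat.), CH2Cl2, 0 to 40 °C
Reagents that add atoms: chloromethyl methyl ether COCCl
Why: Alkylation of the hindered secondary alcohol by a reactive chloromethyl ether under amine base (no silyl migration); the small acetal survives strong base and can bind lithium in step 10.

Step 6
Reactants: 7 tert-butyl{[(2R,3S,4S,5S)-4-(methoxymethoxy)-3,5-dimethylhept-6-en-2-yl]oxy}dimethylsilane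
Product: 8 (2R,3R,4S,5R)-5-[(tert-butyldimethylsilyl)oxy]-3-(methoxymethoxy)-2,4-dimethylhexanal
Conditions: O3, CH2Cl2, −78 °C; PPh3
Reagents that add atoms: ozone [O-][O+]=O
Why: Ozonolysis with reductive work-up cleaves the terminal alkene to the aldehyde and reveals the future C8 without touching the α-stereocentre.

Step 7
Reactants: 8 (2R,3R,4S,5R)-5-[(tert-butyldimethylsilyl)oxy]-3-(methoxymethoxy)-2,4-dimethylhexanal, 9 methyl propanoate
Product: 11 methyl (4S,5S,6S,7R)-7-[(tert-butyldimethylsilyl)oxy]-3-hydroxy-5-(methoxymethoxy)-2,4,6-trimethyloctanoate (C2/C3 epimers), via lithium enolate 10 (not isolated)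
Conditions: LiN(iPr)2, THF, −78 °C; 9; then 8, −78 °C
Reagents that add atoms: none
Why: Aldol addition of the lithium ester enolate 10 to the aldehyde; both new centres are erased in steps 8 and 9, so no selectivity is needed.

Step 8
Reactants: 11 methyl (4S,5S,6S,7R)-7-[(tert-butyldimethylsilyl)oxy]-3-hydroxy-5-(methoxymethoxy)-2,4,6-trimethyloctanoate (C2/C3 epimers)
Product: 12 methyl (4R,5R,6S,7R)-7-[(tert-butyldimethylsilyl)oxy]-5-(methoxymethoxy)-2,4,6-trimethyl-3-oxooctanoate (C2 epimers)
Conditions: Dess–Martin periodinane, CH2Cl2, 25 °C
Reagents that add atoms: none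
Why: Dess–Martin oxidation of the secondary alcohol under neutral conditions gives the β-keto ester; C3' is not the most acidic position and should keep its configuration.

Step 9
Reactants: 12 methyl (4R,5R,6S,7R)-7-[(tert-butyldimethylsilyl)oxy]-5-(methoxymethoxy)-2,4,6-trimethyl-3-oxooctanoate (C2 epimers)
Product: 14 methyl (2Z)-2-[(3R,4R,5R,6R)-4-(methoxymethoxy)-3,5,6-trimethyloxan-2-ylidene]propanoate, via hemiketal 13 (not isolated)
Conditions: HF·pyridine, THF, 0 to 25 °C; then (CF3CO)2O, pyridine, CH2Cl2, 0 °C
Reagents that add atoms: none
Why: Fluoride removes the silyl group and the freed C6' hydroxyl closes onto the ketone to hemiketal 13; trifluoroacetylation of the anomeric hydroxyl and loss of the acidic ester α-proton (dehydration under non-equilibrating conditions) should give the conjugated exocyclic alkene. The Z isomer, with the flat ester beside O1' and only a methyl beside the branched C3', is expected to prevail, and allylic 1,3-strain keeps C3'–H in the alkene plane, which protects C3'.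

Step 10
Reactants: 14 methyl (2Z)-2-[(3R,4R,5R,6R)-4-(methoxymethoxy)-3,5,6-trimethyloxan-2-ylidene]propanoate, 15 methyl 2-methyl-3-oxopentanoate
Product: 18 methyl 4-(methoxymethoxy)-2,3,5,7,9,11-hexamethyl-8,10-dioxo-1-oxaspiro[5.5]undecane-7-carboxylate (spiro dione ester; C6 unfixed), via dilithium dianion 16 (not isolated), via Michael adduct bis-enolate 17 (not isolated)
Conditions: 15 (3 equiv), LiN(iPr)2 (6.3 equiv), THF, 0 °C; 14, −78 to 40 °C; 1 M HCl, 0 °C
Reagents that add atoms: none
Why: Proposed new method: the terminal carbanion of dianion 16 should add to C8 of 14 (the ester carbonyl of a vinylogous carbonate is too deactivated for 1,2-attack), the C4 ester enolate of 17 then closes onto the ester carbon C5 in a 6-(enolexo)-exo-trig Dieckmann step, and loss of methoxide locks the ring irreversibly as the lithium diketonate; the closest known reaction type is the Michael–Dieckmann (Michael–Claisen) annulation of ketone enolates or keto ester dianions with simple acrylates to cyclohexane-1,3-diones, not yet shown for a tetrasubstituted β-alkoxyacrylate. Enolate 17 can expel O1' and regain it by 6-exo-trig oxa-Michael addition, so C8 is expected to be settled in this equilibrium: with C3'–H held in the alkene plane by allylic 1,3-strain, O1' returns anti to the C3' methyl, which leaves C7 axial (cis to the axial C4' oxygen) and the larger C4 equatorial as in the target, and the small lithium-binding methoxymethyl ether keeps that 1,3-diaxial contact tolerable. C4 is set in the Dieckmann transition state, where the lithium enolate oxygen can chelate O1' and the flat enolate carbon stays away from the branched C3', so the ester ends on the O1' side and the methyl on the C3' side. C7 should end with its methyl equatorial in the new ring, because the other epimer suffers a 1,3-diaxial clash with the C4 methyl and excess 16 can equilibrate C7 through reversible deprotonation of the diketonate. The step needs conjugate addition to win over carbonyl addition and over deprotonation at C3'; the first is secured by the push–pull ester and the second by the same allylic strain, which keeps C3'–H orthogonal to the π system.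

Step 11
Reactants: 18 methyl 4-(methoxymethoxy)-2,3,5,7,9,11-hexamethyl-8,10-dioxo-1-oxaspiro[5.5]undecane-7-carboxylate (spiro dione ester; C6 unfixed)
Product: 19 methyl 9-chloro-4-(methoxymethoxy)-2,3,5,7,9,11-hexamethyl-8,10-dioxo-1-oxaspiro[5.5]undecane-7-carboxylate (6-chloro dione; C6 epimers)
Conditions: NCS, CH2Cl2, 0 to 25 °C
Reagents that add atoms: N-chlorosuccinimide O=C1CCC(=O)N1Cl
Why: Electrophilic chlorination of the enolised 1,3-dione at C6, its only nucleophilic carbon. The chloride removes the acidic hydrogen, so the two carbonyls now behave as ketones and no enolate can later expel the lactone oxygen; either C6 epimer serves because C6 is made planar again in step 15.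

Step 12
Reactants: 19 methyl 9-chloro-4-(methoxymethoxy)-2,3,5,7,9,11-hexamethyl-8,10-dioxo-1-oxaspiro[5.5]undecane-7-carboxylate (6-chloro dione; C6 epimers)
Product: 21 (1R,3'R,4S,4'R,5'R,6'R,7S,8S)-6-chloro-4'-(methoxymethoxy)-3',4,5',6,6',7-hexamethylspiro[2-oxabicyclo[2.2.2]octane-8,2'-oxane]-3,5-dione (C6 epimers), via cis-hydroxy ester 20 (not isolated)
Conditions: NaBH4, CeCl3·7H2O, MeOH–THF, −78 °C; then camphorsulfonic acid (cat.), PhMe, 60 °C
Reagents that add atoms: none
Why: Luche reduction: hydride should go to C1, flanked by one tertiary carbon, rather than to C5 between two quaternary carbons, and should enter anti to the axial O1' so that the hydroxyl of 20 is cis to the ester. Acid-catalysed transesterification then closes the bridged lactone, which only the cis alcohol can do; any loss of the acetal here is harmless because step 13 removes it.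

Step 13
Reactants: 21 (1R,3'R,4S,4'R,5'R,6'R,7S,8S)-6-chloro-4'-(methoxymethoxy)-3',4,5',6,6',7-hexamethylspiro[2-oxabicyclo[2.2.2]octane-8,2'-oxane]-3,5-dione (C6 epimers)
Product: 22 (1R,3'R,4S,4'R,5'S,6'R,7S,8S)-6-chloro-4'-hydroxy-3',4,5',6,6',7-hexamethylspiro[2-oxabicyclo[2.2.2]octane-8,2'-oxane]-3,5-dione (C6 epimers)
Conditions: Me2BBr, CH2Cl2, −78 °C; aq. NaHCO3
Reagents that add atoms: none
Why: Lewis-acid cleavage of the acetal C–O bond by the bromoborane at −78 °C, a temperature at which lactone, ketone, tertiary chloride and the ring ether are inert.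

Step 14
Reactants: 22 (1R,3'R,4S,4'R,5'S,6'R,7S,8S)-6-chloro-4'-hydroxy-3',4,5',6,6',7-hexamethylspiro[2-oxabicyclo[2.2.2]octane-8,2'-oxane]-3,5-dione (C6 epimers)
Product: 23 (1R,3'R,4S,4'R,5'R,6'R,7S,8S)-6-chloro-3',4,5',6,6',7-hexamethyl-3,5-dioxospiro[2-oxabicyclo[2.2.2]octane-8,2'-oxan]-4'-yl acetate (C6 epimers)
Conditions: Ac2O, DMAP, pyridine, CH2Cl2, 25 to 40 °C
Reagents that add atoms: acetic anhydride CC(=O)OC(C)=O
Why: DMAP-catalysed acylation of the hindered axial alcohol; the amine base is harmless because C6 carries no hydrogen.

Step 15
Reactants: 23 (1R,3'R,4S,4'R,5'R,6'R,7S,8S)-6-chloro-3',4,5',6,6',7-hexamethyl-3,5-dioxospiro[2-oxabicyclo[2.2.2]octane-8,2'-oxan]-4'-yl acetate (C6 epimers)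
Product: 24 (1R,3'R,4S,4'R,5'R,6S,6'R,7S,8S)-3',4,5',6,6',7-hexamethyl-3,5-dioxospiro[2-oxabicyclo[2.2.2]octane-8,2'-oxan]-4'-yl acetate
Conditions: Bu3SnH, AIBN (cat.), PhH, 80 °C
Reagents that add atoms: none
Why: Radical chain dehalogenation: the tin radical abstracts chlorine and the planar α-keto radical at C6 takes hydrogen from Bu3SnH on the open face between the lactone and ketone bridges, the other face being screened by the C7–C8 bridge and the pyran, which places the methyl on the C7–C8 side as in the target. No enolate is formed, so the β-acyloxy ketone and the kinetic configuration at C6 should survive.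

## Compound list

1 | methyl (R)-3-hydroxybutanoate | COC(=O)C[C@@H](C)O | starting material
2 | dilithium alkoxide enolate of 1 | [Li+].[Li+].COC([O-])=C[C@@H](C)[O-] | intermediate
3 | methyl (2R,3R)-3-hydroxy-2-methylbutanoate | COC(=O)[C@H](C)[C@@H](C)O | intermediate
4 | methyl (2R,3R)-3-[(tert-butyldimethylsilyl)oxy]-2-methylbutanoate | COC(=O)[C@H](C)[C@@H](C)O[Si](C)(C)C(C)(C)C | intermediate
5 | (2R,3R)-3-[(tert-butyldimethylsilyl)oxy]-2-methylbutanal | O=C[C@H](C)[C@@H](C)O[Si](C)(C)C(C)(C)C | intermediate
6 | (3S,4S,5S,6R)-6-[(tert-butyldimethylsilyl)oxy]-3,5-dimethylhept-1-en-4-ol | C=C[C@H](C)[C@H](O)[C@H](C)[C@@H](C)O[Si](C)(C)C(C)(C)C | intermediate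
7 | tert-butyl{[(2R,3S,4S,5S)-4-(methoxymethoxy)-3,5-dimethylhept-6-en-2-yl]oxy}dimethylsilane | C=C[C@H](C)[C@H](OCOC)[C@H](C)[C@@H](C)O[Si](C)(C)C(C)(C)C | intermediate
8 | (2R,3R,4S,5R)-5-[(tert-butyldimethylsilyl)oxy]-3-(methoxymethoxy)-2,4-dimethylhexanal | O=C[C@H](C)[C@H](OCOC)[C@H](C)[C@@H](C)O[Si](C)(C)C(C)(C)C | intermediate
9 | methyl propanoate | CCC(=O)OC | starting material
10 | lithium enolate of 9 | [Li+].CC=C([O-])OC | intermediate
11 | methyl (4S,5S,6S,7R)-7-[(tert-butyldimethylsilyl)oxy]-3-hydroxy-5-(methoxymethoxy)-2,4,6-trimethyloctanoate (C2/C3 epimers) | COC(=O)C(C)C(O)[C@H](C)[C@H](OCOC)[C@H](C)[C@@H](C)O[Si](C)(C)C(C)(C)C | intermediate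
12 | methyl (4R,5R,6S,7R)-7-[(tert-butyldimethylsilyl)oxy]-5-(methoxymethoxy)-2,4,6-trimethyl-3-oxooctanoate (C2 epimers) | COC(=O)C(C)C(=O)[C@H](C)[C@H](OCOC)[C@H](C)[C@@H](C)O[Si](C)(C)C(C)(C)C | intermediate
13 | methyl 2-[(3R,4R,5R,6R)-2-hydroxy-4-(methoxymethoxy)-3,5,6-trimethyloxan-2-yl]propanoate (anomers; side-chain epimers) | COCO[C@@H]1[C@H](C)[C@@H](C)OC(O)(C(C)C(=O)OC)[C@@H]1C | intermediate
14 | methyl (2Z)-2-[(3R,4R,5R,6R)-4-(methoxymethoxy)-3,5,6-trimethyloxan-2-ylidene]propanoate | COCO[C@@H]1[C@H](C)[C@@H](C)O/C(=C(/C)C(=O)OC)[C@@H]1C | intermediate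
15 | methyl 2-methyl-3-oxopentanoate | CCC(=O)C(C)C(=O)OC | starting material
16 | dilithium dianion of 15 | [Li+].[Li+].CC=C([O-])C(C)=C([O-])OC | intermediate
17 | dilithium bis-enolate of the Michael adduct (C4 ester enolate plus keto ester enolate; C7–C8 formed) | [Li+].[Li+].COCO[C@@H]1[C@H](C)[C@@H](C)O[C@]([C@@H]1C)(C(C)=C([O-])OC)[C@@H](C)C([O-])=C(C)C(=O)OC | intermediate
18 | methyl 4-(methoxymethoxy)-2,3,5,7,9,11-hexamethyl-8,10-dioxo-1-oxaspiro[5.5]undecane-7-carboxylate; pyran centres as in 14, C8 and C7 as in 24, ester on C4 cis to O1', C6 unfixed (largely enol) | COCO[C@@H]1[C@H](C)[C@@H](C)O[C@@]2([C@@H]1C)[C@@H](C)C(=O)C(C)C(=O)[C@@]2(C)C(=O)OC | intermediate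
19 | 6-chloro derivative of 18 (chlorine on the carbon between the two ketones; C6 epimers) | COCO[C@@H]1[C@H](C)[C@@H](C)O[C@@]2([C@@H]1C)[C@@H](C)C(=O)C(C)(Cl)C(=O)[C@@]2(C)C(=O)OC | intermediate
20 | cis-hydroxy ester: 19 with C1 reduced to the alcohol whose hydroxyl is cis to the C4 ester | COCO[C@@H]1[C@H](C)[C@@H](C)O[C@@]2([C@@H]1C)[C@@H](C)[C@@H](O)C(C)(Cl)C(=O)[C@@]2(C)C(=O)OC | intermediate
21 | (1R,3'R,4S,4'R,5'R,6'R,7S,8S)-6-chloro-4'-(methoxymethoxy)-3',4,5',6,6',7-hexamethylspiro[2-oxabicyclo[2.2.2]octane-8,2'-oxane]-3,5-dione (C6 epimers) | COCO[C@@H]1[C@H](C)[C@@H](C)O[C@@]2([C@@H]1C)[C@@H](C)[C@H]1OC(=O)[C@]2(C)C(=O)C1(C)Cl | intermediate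
22 | (1R,3'R,4S,4'R,5'S,6'R,7S,8S)-6-chloro-4'-hydroxy-3',4,5',6,6',7-hexamethylspiro[2-oxabicyclo[2.2.2]octane-8,2'-oxane]-3,5-dione (C6 epimers) | O[C@@H]1[C@H](C)[C@@H](C)O[C@@]2([C@@H]1C)[C@@H](C)[C@H]1OC(=O)[C@]2(C)C(=O)C1(C)Cl | intermediate
23 | (1R,3'R,4S,4'R,5'R,6'R,7S,8S)-6-chloro-3',4,5',6,6',7-hexamethyl-3,5-dioxospiro[2-oxabicyclo[2.2.2]octane-8,2'-oxan]-4'-yl acetate (C6 epimers) | CC(=O)O[C@@H]1[C@H](C)[C@@H](C)O[C@@]2([C@@H]1C)[C@@H](C)[C@H]1OC(=O)[C@]2(C)C(=O)C1(C)Cl | intermediate
24 | (1R,3'R,4S,4'R,5'R,6S,6'R,7S,8S)-3',4,5',6,6',7-hexamethyl-3,5-dioxospiro[2-oxabicyclo[2.2.2]octane-8,2'-oxan]-4'-yl acetate | CC(=O)O[C@@H]1[C@H](C)[C@@H](C)O[C@@]2([C@@H]1C)[C@@H](C)[C@H]1OC(=O)[C@]2(C)C(=O)[C@H]1C | target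

## Step count and least certain steps

Total: 15 steps. Longest linear sequence: 15 steps from 1; 9 and 15 are commercial and enter directly.

**Step 10 (key step).** The most likely failure is that no conjugate addition takes place at the tetrasubstituted, donor-substituted acceptor and the dianion instead acts as a base at C3'. That would quench the reagent and lead to epimerisation at C3' or elimination of the C4' ether. Next in likelihood are poor control at C8 and C7 if the ring-opening/oxa-Michael equilibrium is slow relative to cyclisation, and stalling at the ring-opened enoate. The fallback uses known chemistry; it sets out from 13 (isolated after the fluoride stage of step 9) and from 15, and returns at 18. 15 would be silylated twice (Me3SiCl/Et3N, then LiN(iPr)2/Me3SiCl) to the 1,3-bis(trimethylsilyloxy)diene F1. Me3SiOTf in CH2Cl2 at −78 °C would ionise 13 to its cyclic oxocarbenium ion; any 14 formed by proton loss re-enters as its O-silylated oxocarbenium form. The terminal carbon of F1 would add in a vinylogous Mukaiyama reaction, a known reaction of ketal-derived oxocarbenium ions. Axial attack on the half-chair with the C4' oxygen pseudoaxial should give keto diester F2 with C7 axial. A classical Dieckmann condensation of F2 (NaOMe, MeOH, 60 °C) would then close the carbocycle to 18 under thermodynamic control.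

**Step 9.** The dehydration may run toward C3' (endocyclic enol ether), or the cation may equilibrate and epimerise C3', whose epimer is probably the more stable alkoxyacrylate. The fallback sets out from 12 and returns at 14. The sodium enolate of 12 (NaH, THF) would be O-sulfonylated with PhNTf2 to enol triflate F3. HF·pyridine would free the C6' hydroxyl (hydroxy enol triflate F4), and K2CO3 in MeCN would close the ring by conjugate addition and loss of triflate. This addition–elimination can only place the double bond exocyclic and conjugated, and C3' never sits next to a cation.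

**Step 12.** Hydride may enter from the wrong face of C1, methoxide may cleave the 2-chloro-1,3-dione by retro-Claisen ring opening, or the transesterification may be slow at the neopentyl-type ester. The fallback sets out from 19 and returns at 21. A Meerwein–Ponndorf–Verley reduction (Al(OiPr)3, 2-propanol, PhMe, 80 °C), a classical method for α-halo ketones, makes hydride transfer reversible in a non-nucleophilic medium. The cis alcohol 20 is drained by lactonisation on aluminium to 21, whereas the trans-hydroxy ester F5 is re-oxidised to 19 by the acetone formed and fed back.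

**Step 15.** Hydrogen-atom transfer may be poorly face-selective, and the kinetic epimer may equilibrate on handling. The fallback sets out from 23 and returns at 24. The reduction is run to completion regardless of selectivity. The mixture of 24 and its C6 epimer F6 is converted with Me3SiOTf and 2,6-lutidine (no free enolate) into the single silyl enol ether F7. F7 is protonated at −78 °C with one equivalent of anhydrous HCl in CH2Cl2; the proton should again enter from the open lactone-side face.

## Further compounds

F1 | step 10 | [(1-methoxy-2-methylpenta-1,3-diene-1,3-diyl)bis(oxy)]bis(trimethylsilane) (geometrical isomers) | CC=C(O[Si](C)(C)C)C(C)=C(OC)O[Si](C)(C)C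
F2 | step 10 | methyl 4-[2-(1-methoxy-1-oxopropan-2-yl)-4-(methoxymethoxy)-3,5,6-trimethyloxan-2-yl]-2-methyl-3-oxopentanoate (ring centres and C7 as in 18; ester α-carbons unfixed) | COCO[C@@H]1[C@H](C)[C@@H](C)O[C@]([C@@H]1C)(C(C)C(=O)OC)[C@@H](C)C(=O)C(C)C(=O)OC
F3 | step 9 | methyl (4R,5R,6S,7R)-7-[(tert-butyldimethylsilyl)oxy]-5-(methoxymethoxy)-2,4,6-trimethyl-3-{[(trifluoromethyl)sulfonyl]oxy}oct-2-enoate (E/Z) | COC(=O)C(C)=C(OS(=O)(=O)C(F)(F)F)[C@H](C)[C@H](OCOC)[C@H](C)[C@@H](C)O[Si](C)(C)C(C)(C)C
F4 | step 9 | methyl (4R,5R,6R,7R)-7-hydroxy-5-(methoxymethoxy)-2,4,6-trimethyl-3-{[(trifluoromethyl)sulfonyl]oxy}oct-2-enoate (E/Z) | COC(=O)C(C)=C(OS(=O)(=O)C(F)(F)F)[C@H](C)[C@H](OCOC)[C@H](C)[C@@H](C)O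
F5 | step 12 | trans-hydroxy ester, the C1 epimer of 20 (hydroxyl trans to the C4 ester) | COCO[C@@H]1[C@H](C)[C@@H](C)O[C@@]2([C@@H]1C)[C@@H](C)[C@H](O)C(C)(Cl)C(=O)[C@@]2(C)C(=O)OC
F6 | step 15 | C6 epimer of 24, (1R,3'R,4S,4'R,5'R,6R,6'R,7S,8S)-3',4,5',6,6',7-hexamethyl-3,5-dioxospiro[2-oxabicyclo[2.2.2]octane-8,2'-oxan]-4'-yl acetate | CC(=O)O[C@@H]1[C@H](C)[C@@H](C)O[C@@]2([C@@H]1C)[C@@H](C)[C@H]1OC(=O)[C@]2(C)C(=O)[C@@H]1C
F7 | step 15 | trimethylsilyl enol ether of 24 (C5–O–Si, C5=C6) | CC(=O)O[C@@H]1[C@H](C)[C@@H](C)O[C@@]2([C@@H]1C)[C@@H](C)[C@H]1OC(=O)[C@]2(C)C(O[Si](C)(C)C)=C1C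
A1 | alternative 1 | spiro-oxetane on the cage (C5 silyl ether, vinyl side chain) | C=C[C@@H](C)[C@@H]1O[C@@]2([C@@H]1C)[C@@H](C)[C@H]3OC(=O)[C@]2(C)[C@H](O[Si](C)(C)C(C)(C)C)[C@@H]3C
A2 | alternative 1 | cage ketone, 5-[(tert-butyldimethylsilyl)oxy]-4,6,7-trimethyl-2-oxabicyclo[2.2.2]octane-3,8-dione | O=C1[C@@H](C)[C@H]2OC(=O)[C@]1(C)[C@H](O[Si](C)(C)C(C)(C)C)[C@@H]2C
A3 | alternative 1 | (3R,4Z)-3-methylhexa-1,4-diene | C=C[C@@H](C)/C=C\C
A4 | alternative 2 | C4' tert-butyldimethylsilyl ether of deacetyl-24 | CC(C)(C)[Si](C)(C)O[C@@H]1[C@H](C)[C@@H](C)O[C@@]2([C@@H]1C)[C@@H](C)[C@H]1OC(=O)[C@]2(C)C(=O)[C@H]1C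
A5 | alternative 2 | spiro δ-lactone with the C6–C5 chain on C1 as N-methoxy-N-methyl amide (C4 unfixed) | CC(C)(C)[Si](C)(C)O[C@@H]1[C@H](C)[C@@H](C)O[C@@]2([C@@H]1C)[C@@H](C)[C@@H](OC(=O)C2C)[C@H](C)C(=O)N(C)OC
A6 | alternative 3 | spiro tetrahydropyran-4-one on the cage (C6 as in A7) | O=C1[C@H](C)[C@@H](C)O[C@@]2([C@@H]1C)[C@@H](C)[C@H]1OC(=O)[C@]2(C)C(=O)[C@@H]1C
A7 | alternative 3 | meso 4,6,7-trimethyl-2-oxabicyclo[2.2.2]octane-3,5,8-trione | O=C1[C@@H](C)[C@H]2OC(=O)[C@]1(C)C(=O)[C@@H]2C
A8 | alternative 3 | (2Z,4E)-4-methyl-3-[(trimethylsilyl)oxy]hexa-2,4-diene | C/C=C(\O[Si](C)(C)C)/C(C)=C/C
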